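## Retrosynthetic overview

- Ring numbering of the target: C1 (CH–OAc), C2 (CH2), C3 (=CH), C4 (=C–Me), C5 (CH–CH2OAr), C6 (CMe2). The acetate and the PMB removal come last; C5–H and the C3=C4 alkene come from a reductive 1,3-transposition of a C3-enone tosylhydrazone; the aryl ether comes from a Mitsunobu reaction with umbelliferone.
- The C3-enone (C4=C5, CH2OH on C5) comes from a vinylogous ester (C5=O, C3–OEt) by hydroxymethyl addition and Stork–Danheiser transposition.
- Key disconnection: the vinylogous ester is cut into a 3-alkoxy-2,2-dimethylcyclobutanone and 1-ethoxyprop-1-yne. A nickel-catalysed, strain-release [4+2] ring expansion forms C2–C3 and C4–C5 in one operation while the C2–C5 bond of the four-membered ring breaks.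
- Enabling feature: the contiguous C2–C1–C6–C5 unit (CH2, CH–O, quaternary CMe2, ring carbon) is exactly a 3-alkoxy-2,2-dimethylcyclobutanone with C5 as carbonyl. The gem-dimethyl C6 forces cleavage on the CH2 side, and the trisubstituted C3=C4(Me) unit is a two-carbon alkyne.
- Ring order: the cyclobutane first ([2+2] of dimethylketene with a ketene acetal, C1 set by a ketoreductase), then its expansion to the cyclohexene (the only carbocycle built); the coumarin is brought in intact.

Key step: step 5

Assumption: the SMILES is read as the (1R,5R) isomer with the acetoxy and aryloxymethyl groups trans, and an R-selective ketoreductase is taken to be available from a commercial enzyme panel.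

## Route

Step 1
Reactants: 1 2-bromo-2-methylpropanoyl bromide; 2 1,1-diethoxyethene
Product: 4 3,3-diethoxy-2,2-dimethylcyclobutan-1-one, via dimethylketene 3 (not isolated)
Conditions: Zn dust, EtOAc, 0 °C, N2; ketene solution distilled into 2, Et2O, 0 °C to rt
Reagents that add atoms: none
Why: Zinc dehalogenation of 1 gives dimethylketene, which undergoes a thermal ketene [2+2] cycloaddition with the electron-rich ketene acetal; the nucleophilic CH2 of 2 bonds to the ketene carbonyl carbon and the acetal carbon closes onto the CMe2 terminus, so the acetal lies next to the quaternary carbon and no stereocenter is formed.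

Step 2
Reactants: 4 3,3-diethoxy-2,2-dimethylcyclobutan-1-one
Product: 5 (1R)-3,3-diethoxy-2,2-dimethylcyclobutan-1-ol
Conditions: ketoreductase (anti-Prelog, R-selective), NADP+ (cat.), iPrOH (10 vol %), phosphate buffer pH 7, 30 °C
Reagents that add atoms: none
Why: Ketoreductase (alcohol dehydrogenase class) asymmetric carbonyl reduction: the enzyme pocket tells the quaternary flank from the CH2 flank and delivers hydride from NADPH to one carbonyl face, and an anti-Prelog enzyme is chosen so that the carbinol (the future C1) is R.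

Step 3
Reactants: 5 (1R)-3,3-diethoxy-2,2-dimethylcyclobutan-1-ol
Product: 6 1-({[(1R)-3,3-diethoxy-2,2-dimethylcyclobutyl]oxy}methyl)-4-methoxybenzene
Conditions: NaH, PMBCl, Bu4NI (cat.), THF/DMF, 0 °C to rt
Reagents that add atoms: 4-methoxybenzyl chloride, COc1ccc(CCl)cc1
Why: Williamson etherification of the sodium alkoxide proceeds at oxygen with retention at the carbinol carbon and installs an ether that should survive nickel catalysis, Grignard addition and mild acid.

Step 4
Reactants: 6 1-({[(1R)-3,3-diethoxy-2,2-dimethylcyclobutyl]oxy}methyl)-4-methoxybenzene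
Product: 7 (3R)-3-[(4-methoxyphenyl)methoxy]-2,2-dimethylcyclobutan-1-one
Conditions: 1 M HCl, THF, 0 °C to rt
Reagents that add atoms: water, O
Why: Acid-catalysed acetal hydrolysis unmasks the ketone at the former acetal carbon (the future C5), while the ether-bearing stereocenter is β to the new carbonyl and therefore cannot epimerise by enolisation.

Step 5
Reactants: 7 (3R)-3-[(4-methoxyphenyl)methoxy]-2,2-dimethylcyclobutan-1-one; 8 1-ethoxyprop-1-yne
Product: 9 (5R)-3-ethoxy-5-[(4-methoxyphenyl)methoxy]-2,6,6-trimethylcyclohex-2-en-1-one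
Conditions: Ni(cod)2 (10 mol %), PCy3 (20 mol %), toluene, 60 °C, 8 (2 equiv) added slowly by syringe pump
Reagents that add atoms: none
Why: Proposed new method: zerovalent nickel couples the carbonyl of 7 and the alkyne oxidatively to a spiro oxanickelacyclopentene, with the C–C bond formed at the nucleophilic methyl-bearing carbon of the alkynyl ether (C4–C5) and nickel on the ethoxy-bearing carbon; β-carbon elimination, driven by release of the cyclobutane strain, then breaks the C(O)–CH2 bond to give a seven-membered nickelacycle, and C(sp3)–C(sp2) reductive elimination forms C2–C3. The closest known reaction type is the Ni(cod)2/phosphine-catalysed intermolecular insertion of internal alkynes into cyclobutanones and azetidin-3-ones, which gives cyclohexenones and dehydropiperidinones; new here are the alkynyl ether partner and the 3-alkoxy-2,2-dimethyl substitution. The six-membered ring is closed by this ring expansion (reductive elimination from the seven-membered metallacycle, a formal [4+2] of the C5–C6–C1–C2 unit with the alkyne), not by a Baldwin-type cyclisation. No stereocenter is created: C1 never bonds to nickel, so its R configuration should be carried over unchanged. The step needs site selectivity for the C(O)–CH2 bond, secured by the quaternary C6 (cleavage on that side would require a tertiary alkylnickel, and 2-substituted four-membered ketones are known to react at the less substituted bond), and it needs the alkyne orientation, secured by the polarisation of the alkynyl ether as in nickel-mediated couplings of ynamides with carbonyl compounds. Reductive elimination must also outrun β-alkoxide and β-hydride elimination at C1 in the seven-membered nickelacycle, which is why the bulky electron-rich PCy3 is chosen, and slow addition of 8 counters its cyclotrimerisation.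

Step 6
Reactants: 9 (5R)-3-ethoxy-5-[(4-methoxyphenyl)methoxy]-2,6,6-trimethylcyclohex-2-en-1-one; 10 (chloromethyl)dimethyl(propan-2-yloxy)silane
Product: 13 (5R)-3-(hydroxymethyl)-5-[(4-methoxyphenyl)methoxy]-2,4,4-trimethylcyclohex-2-en-1-one, via silylmethyl carbinol 11 (not isolated), via diol 12 (not isolated)
Conditions: 10, Mg, THF (Grignard formation); 9, LaCl3·2LiCl, THF, 0 °C; then KF, KHCO3, 30% H2O2, MeOH/THF, rt; then 1 M HCl, THF, 0 °C
Reagents that add atoms: hydrogen peroxide, OO; water, O
Why: Nucleophilic hydroxymethylation followed by Stork–Danheiser transposition: the silylmethyl Grignard reagent adds 1,2 to the C5 carbonyl, Tamao–Fleming oxidation turns C–Si into C–OH, and acid ionises the tertiary allylic alcohol through the ethoxy-stabilised cation to unveil the C3 ketone with the C4=C5 alkene, so the transient carbinol stereocenter is destroyed and its configuration does not matter.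

Step 7
Reactants: 13 (5R)-3-(hydroxymethyl)-5-[(4-methoxyphenyl)methoxy]-2,4,4-trimethylcyclohex-2-en-1-one; 14 7-hydroxy-2H-chromen-2-one (umbelliferone)
Product: 15 7-{[(5R)-5-[(4-methoxyphenyl)methoxy]-2,6,6-trimethyl-3-oxocyclohex-1-en-1-yl]methoxy}-2H-chromen-2-one
Conditions: PPh3, DIAD, THF, 0 °C to rt
Reagents that add atoms: none
Why: Mitsunobu etherification: the primary allylic alcohol is activated as its oxyphosphonium ion and displaced (SN2 at CH2) by the phenoxide of the acidic umbelliferone, with no stereocenter involved and the ketone and PMB ether inert.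

Step 8
Reactants: 15 7-{[(5R)-5-[(4-methoxyphenyl)methoxy]-2,6,6-trimethyl-3-oxocyclohex-1-en-1-yl]methoxy}-2H-chromen-2-one
Product: 16 N'-[(5R)-5-[(4-methoxyphenyl)methoxy]-2,4,4-trimethyl-3-{[(2-oxo-2H-chromen-7-yl)oxy]methyl}cyclohex-2-en-1-ylidene]-4-methylbenzenesulfonohydrazide
Conditions: TsNHNH2, PPTS (cat.), EtOH, 40 °C
Reagents that add atoms: 4-methylbenzenesulfonohydrazide, Cc1ccc(cc1)S(=O)(=O)NN
Why: Acid-catalysed condensation of the enone carbonyl with tosylhydrazide gives the α,β-unsaturated tosylhydrazone needed for the reductive transposition, and the C1 stereocenter is untouched.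

Step 9
Reactants: 16 N'-[(5R)-5-[(4-methoxyphenyl)methoxy]-2,4,4-trimethyl-3-{[(2-oxo-2H-chromen-7-yl)oxy]methyl}cyclohex-2-en-1-ylidene]-4-methylbenzenesulfonohydrazide
Product: 19 7-{[(1R,5R)-5-[(4-methoxyphenyl)methoxy]-2,6,6-trimethylcyclohex-2-en-1-yl]methoxy}-2H-chromen-2-one, via allylic tosylhydrazine 17 (not isolated), via allylic diazene 18 (not isolated)
Conditions: catecholborane, CHCl3, 0 °C; then NaOAc·3H2O, reflux
Reagents that add atoms: none
Why: Reductive 1,3-transposition of an enone tosylhydrazone: catecholborane should deliver hydride to C3 on the face anti to the C1 ether (as in 1,2-reductions of 5-substituted cyclohexenones), and after loss of sulfinate the allylic diazene passes its hydrogen suprafacially to C5 in a retro-ene step with loss of N2, which places C5–H cis to the C1 oxygen (CH2OAr trans) and fixes the alkene at C3=C4.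

Step 10
Reactants: 19 7-{[(1R,5R)-5-[(4-methoxyphenyl)methoxy]-2,6,6-trimethylcyclohex-2-en-1-yl]methoxy}-2H-chromen-2-one
Product: 20 7-{[(1R,5R)-5-hydroxy-2,6,6-trimethylcyclohex-2-en-1-yl]methoxy}-2H-chromen-2-one
Conditions: DDQ, CH2Cl2/pH 7 buffer (10:1), 0 °C to rt
Reagents that add atoms: none
Why: Oxidative PMB cleavage by DDQ (hydride abstraction at the electron-rich benzylic position, then hydrolysis of the oxocarbenium ion) frees the C1 alcohol under neutral conditions that should leave the trisubstituted alkene, the C5 stereocenter and the coumarin untouched.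

Step 11
Reactants: 20 7-{[(1R,5R)-5-hydroxy-2,6,6-trimethylcyclohex-2-en-1-yl]methoxy}-2H-chromen-2-one
Product: 21 (1R,5R)-4,6,6-trimethyl-5-{[(2-oxo-2H-chromen-7-yl)oxy]methyl}cyclohex-3-en-1-yl acetate
Conditions: Ac2O, pyridine, DMAP (cat.), CH2Cl2, rt
Reagents that add atoms: acetic anhydride, CC(=O)OC(C)=O
Why: DMAP-catalysed acylation of the hindered secondary alcohol occurs at oxygen with retention at C1 and should give the target.

## Compound list

1 | 2-bromo-2-methylpropanoyl bromide | CC(C)(Br)C(Br)=O | starting material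
2 | 1,1-diethoxyethene | C=C(OCC)OCC | starting material
3 | dimethylketene (2-methylprop-1-en-1-one) | CC(C)=C=O | intermediate
4 | 3,3-diethoxy-2,2-dimethylcyclobutan-1-one | CCOC1(OCC)CC(=O)C1(C)C | intermediate
5 | (1R)-3,3-diethoxy-2,2-dimethylcyclobutan-1-ol | CCOC1(OCC)C[C@@H](O)C1(C)C | intermediate
6 | 1-({[(1R)-3,3-diethoxy-2,2-dimethylcyclobutyl]oxy}methyl)-4-methoxybenzene | CCOC1(OCC)C[C@@H](OCc2ccc(OC)cc2)C1(C)C | intermediate
7 | (3R)-3-[(4-methoxyphenyl)methoxy]-2,2-dimethylcyclobutan-1-one | O=C1C[C@@H](OCc2ccc(OC)cc2)C1(C)C | intermediate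
8 | 1-ethoxyprop-1-yne | CCOC#CC | starting material
9 | (5R)-3-ethoxy-5-[(4-methoxyphenyl)methoxy]-2,6,6-trimethylcyclohex-2-en-1-one | COc1ccc(CO[C@@H]2CC(OCC)=C(C)C(=O)C2(C)C)cc1 | intermediate
10 | (chloromethyl)dimethyl(propan-2-yloxy)silane | CC(C)O[Si](C)(C)CCl | starting material
11 | (5R)-1-{[dimethyl(propan-2-yloxy)silyl]methyl}-3-ethoxy-5-[(4-methoxyphenyl)methoxy]-2,6,6-trimethylcyclohex-2-en-1-ol (carbinol configuration not defined) | COc1ccc(CO[C@@H]2CC(OCC)=C(C)C(O)(C[Si](C)(C)OC(C)C)C2(C)C)cc1 | intermediate
12 | (5R)-3-ethoxy-1-(hydroxymethyl)-5-[(4-methoxyphenyl)methoxy]-2,6,6-trimethylcyclohex-2-en-1-ol (carbinol configuration not defined) | COc1ccc(CO[C@@H]2CC(OCC)=C(C)C(O)(CO)C2(C)C)cc1 | intermediate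
13 | (5R)-3-(hydroxymethyl)-5-[(4-methoxyphenyl)methoxy]-2,4,4-trimethylcyclohex-2-en-1-one | COc1ccc(CO[C@@H]2CC(=O)C(C)=C(CO)C2(C)C)cc1 | intermediate
14 | 7-hydroxy-2H-chromen-2-one (umbelliferone) | O=c1ccc2ccc(O)cc2o1 | starting material
15 | 7-{[(5R)-5-[(4-methoxyphenyl)methoxy]-2,6,6-trimethyl-3-oxocyclohex-1-en-1-yl]methoxy}-2H-chromen-2-one | COc1ccc(CO[C@@H]2CC(=O)C(C)=C(COc3ccc4ccc(=O)oc4c3)C2(C)C)cc1 | intermediate
16 | N'-[(5R)-5-[(4-methoxyphenyl)methoxy]-2,4,4-trimethyl-3-{[(2-oxo-2H-chromen-7-yl)oxy]methyl}cyclohex-2-en-1-ylidene]-4-methylbenzenesulfonohydrazide (C=N geometry not defined) | COc1ccc(CO[C@@H]2CC(=NNS(=O)(=O)c3ccc(C)cc3)C(C)=C(COc4ccc5ccc(=O)oc5c4)C2(C)C)cc1 | intermediate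
17 | N'-[(1S,5R)-5-[(4-methoxyphenyl)methoxy]-2,4,4-trimethyl-3-{[(2-oxo-2H-chromen-7-yl)oxy]methyl}cyclohex-2-en-1-yl]-4-methylbenzenesulfonohydrazide (hydrazine nitrogen cis to the PMB ether) | COc1ccc(CO[C@@H]2C[C@H](NNS(=O)(=O)c3ccc(C)cc3)C(C)=C(COc4ccc5ccc(=O)oc5c4)C2(C)C)cc1 | intermediate
18 | 7-{[(3S,5R)-3-diazenyl-5-[(4-methoxyphenyl)methoxy]-2,6,6-trimethylcyclohex-1-en-1-yl]methoxy}-2H-chromen-2-one (diazene cis to the PMB ether) | COc1ccc(CO[C@@H]2C[C@H](N=N)C(C)=C(COc3ccc4ccc(=O)oc4c3)C2(C)C)cc1 | intermediate
19 | 7-{[(1R,5R)-5-[(4-methoxyphenyl)methoxy]-2,6,6-trimethylcyclohex-2-en-1-yl]methoxy}-2H-chromen-2-one | COc1ccc(CO[C@@H]2CC=C(C)[C@@H](COc3ccc4ccc(=O)oc4c3)C2(C)C)cc1 | intermediate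
20 | 7-{[(1R,5R)-5-hydroxy-2,6,6-trimethylcyclohex-2-en-1-yl]methoxy}-2H-chromen-2-one | O[C@@H]1CC=C(C)[C@@H](COc2ccc3ccc(=O)oc3c2)C1(C)C | intermediate
21 | (1R,5R)-4,6,6-trimethyl-5-{[(2-oxo-2H-chromen-7-yl)oxy]methyl}cyclohex-3-en-1-yl acetate | CC(=O)O[C@@H]1CC=C(C)[C@@H](COc2ccc3ccc(=O)oc3c2)C1(C)C | target

## Step count and risks

Total steps: 11. Longest linear sequence: 11 steps (from 1 or 2 to 21).

**Step 5 (Proposed new method).** What may go wrong: nickel-mediated cyclotrimerisation or oligomerisation of the electron-rich alkynyl ether before it meets the ketone, insertion with the reverse orientation, or β-alkoxide elimination from the seven-membered nickelacycle faster than reductive elimination. The fallback keeps the same ring expansion but uses an established alkyne class and known follow-up chemistry; it answers the alkyne-related failures, not the β-alkoxide elimination. Starting from 7, Ni(cod)2/PCy3-catalysed insertion of benzyl(dimethyl)(prop-1-yn-1-yl)silane (toluene, 90 °C) should place silicon on the carbon remote from the carbonyl, as is usual for silyl and aryl alkynes in this insertion. It should give (5R)-3-[benzyl(dimethyl)silyl]-5-[(4-methoxyphenyl)methoxy]-2,6,6-trimethylcyclohex-2-en-1-one F1. Tamao–Fleming oxidation of the alkenylsilane (Bu4NF, then KHCO3, H2O2, MeOH/THF) should give (5R)-5-[(4-methoxyphenyl)methoxy]-2,4,4-trimethylcyclohexane-1,3-dione F2. Acid-catalysed O-ethylation at the less hindered C3 oxygen (EtOH, HC(OEt)3, PPTS) comes back to the route at 9.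

**Step 6.** What may go wrong: deprotonation at C2 (the vinylogous α-position) by the Grignard reagent followed by β-elimination of the PMB alkoxide, sluggish addition to the hindered and deactivated C5 carbonyl, or premature Peterson elimination of the β-hydroxysilane. The fallback replaces organometallic addition and oxidation by epoxide homologation. Starting from 9, Corey–Chaykovsky epoxidation with the small dimethylsulfonium methylide (trimethylsulfonium iodide, KN(SiMe3)2, THF, −10 °C) should give (7R)-5-ethoxy-7-[(4-methoxyphenyl)methoxy]-4,8,8-trimethyl-1-oxaspiro[2.5]oct-4-ene F3. Dilute aqueous acid (0.5 M HCl, THF, 0 °C) should open the vinyl epoxide through the ethoxy-stabilised allyl cation and hydrolyse the enol ether, which comes back to the route at 13.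

**Step 9.** What may go wrong: poor facial selectivity of hydride delivery to the hydrazone carbon (reaction through a conformer with the C1 ether axial), which would erode the cis relationship between C5–H and the C1 oxygen, or loss of the aryloxide by vinylogous elimination if the diazene decomposes by an anionic path. The fallback sets C5 by carbon addition instead of hydrogen delivery. Starting from 9, i-Bu2AlH (toluene, −78 °C) then 1 M HCl (Stork–Danheiser transposition with hydride) should give (5R)-5-[(4-methoxyphenyl)methoxy]-2,4,4-trimethylcyclohex-2-en-1-one F4. CuBr·SMe2-catalysed conjugate addition of the silylmethyl Grignard reagent made from 10 should enter C5 trans to the C1 ether (axial attack anti to the 5-substituent of the enone). Trapping the enolate with N-(5-chloropyridin-2-yl)bis(trifluoromethanesulfonyl)imide should give (3S,5R)-3-{[dimethyl(propan-2-yloxy)silyl]methyl}-5-[(4-methoxyphenyl)methoxy]-2,4,4-trimethylcyclohex-1-en-1-yl trifluoromethanesulfonate F5. Pd(OAc)2/PPh3-catalysed reduction of the enol triflate with HCO2H/Bu3N (DMF, 60 °C) should give {[(1R,5R)-5-[(4-methoxyphenyl)methoxy]-2,6,6-trimethylcyclohex-2-en-1-yl]methyl}dimethyl(propan-2-yloxy)silane F6. Tamao–Fleming oxidation (KF, KHCO3, H2O2, MeOH/THF) should give [(1R,5R)-5-[(4-methoxyphenyl)methoxy]-2,6,6-trimethylcyclohex-2-en-1-yl]methanol F7. Mitsunobu etherification with 14 (PPh3, DIAD, THF) comes back to the route at 19.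

Further compounds
F1 | step 5 | (5R)-3-[benzyl(dimethyl)silyl]-5-[(4-methoxyphenyl)methoxy]-2,6,6-trimethylcyclohex-2-en-1-one | COc1ccc(CO[C@@H]2CC([Si](C)(C)Cc3ccccc3)=C(C)C(=O)C2(C)C)cc1
F2 | step 5 | (5R)-5-[(4-methoxyphenyl)methoxy]-2,4,4-trimethylcyclohexane-1,3-dione | COc1ccc(CO[C@@H]2CC(=O)C(C)C(=O)C2(C)C)cc1
F3 | step 6 | (7R)-5-ethoxy-7-[(4-methoxyphenyl)methoxy]-4,8,8-trimethyl-1-oxaspiro[2.5]oct-4-ene | COc1ccc(CO[C@@H]2CC(OCC)=C(C)C3(CO3)C2(C)C)cc1
F4 | step 9 | (5R)-5-[(4-methoxyphenyl)methoxy]-2,4,4-trimethylcyclohex-2-en-1-one | COc1ccc(CO[C@@H]2CC(=O)C(C)=CC2(C)C)cc1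
F5 | step 9 | (3S,5R)-3-{[dimethyl(propan-2-yloxy)silyl]methyl}-5-[(4-methoxyphenyl)methoxy]-2,4,4-trimethylcyclohex-1-en-1-yl trifluoromethanesulfonate | COc1ccc(CO[C@@H]2CC(OS(=O)(=O)C(F)(F)F)=C(C)[C@@H](C[Si](C)(C)OC(C)C)C2(C)C)cc1
F6 | step 9 | {[(1R,5R)-5-[(4-methoxyphenyl)methoxy]-2,6,6-trimethylcyclohex-2-en-1-yl]methyl}dimethyl(propan-2-yloxy)silane | COc1ccc(CO[C@@H]2CC=C(C)[C@@H](C[Si](C)(C)OC(C)C)C2(C)C)cc1
F7 | step 9 | [(1R,5R)-5-[(4-methoxyphenyl)methoxy]-2,6,6-trimethylcyclohex-2-en-1-yl]methanol | COc1ccc(CO[C@@H]2CC=C(C)[C@@H](CO)C2(C)C)cc1
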